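The earlier runs and the new flask were computed on assumed constants, and the scatter is random.

In a stirred flask of constant volume, the proposed steps have the substrate turn into its tautomer, while the coupling partner meets the tautomer and gives target, meets the substrate and gives the isomer of the product, or decomposes by itself.

| flask | substrate | coupling partner | temperature | remark | time |
|---|---|---|---|---|---|
| maple | 20 mM | 1.5 equiv | 20 °C | run made earlier |  |
| elm | 20 mM | 0.75 equiv | 31 °C | run made earlier |  |
| cedar | 20 mM | 1.1 equiv | 20 °C | run made earlier |  |
| birch | 10 mM | 1.5 equiv | 31 °C | run made earlier |  |
| north-west | 20 mM | 1.50 equiv (fed, over 2.0 h) |  | the addition at 5 °C, then warmed to 25 °C; the feed brings no volume worth counting | 5.0 h |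
| south-west | 20 mM | 1.50 equiv (fed, over 2.0 h) | 25 °C | all else is in the flask from the start; the feed brings no volume worth counting | 5.0 h |
| south | 20 mM | 1.50 equiv | 25 °C | everything together at the start | 5.0 h |
| west | 20 mM | 1.50 equiv (in portions, 4, over 2.0 h) | 25 °C | first portion at the start, last at 2.0 h | 5.0 h |
| north-east | 20 mM | 1.50 equiv |  | everything together at the start at 5 °C, warmed to 25 °C at 2.0 h | 5.0 h |

- maple (time / h: target / %): 0.417: 27.6; 1.00: 41.5; 2.00: 44.7; 5.00: 44.8
- elm (time / h: target / %): 0.833: 16.9; 2.00: 16.0; 4.00: 16.4; 6.00: 17.3
- cedar (time / h: target / %): 0.833: 34.4; 2.00: 37.0; 4.00: 36.6; 6.00: 37.7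
- birch (time / h: target / %): 0.500: 19.3; 1.00: 18.8; 2.50: 18.9; 6.00: 20.1

(each reading ± 0.5 percentage points)

- the numbers in the tables scatter with a standard deviation of 0.5 percentage points
- steps that have been proposed: substrate <-> tautomer; substrate + coupling partner -> isomer of the product; coupling partner + tautomer -> target; coupling partner -> decomposed reagent

* the flask with the highest amount of target, in percent of the substrate charged ("all alike" if they lie within 1.5 percentage points) (north-west / south-west / south / west / north-east / all alike)
* final target, as a percentage of the substrate charged, in north-west
* final target, as a percentage of the substrate charged, in south-west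
* final target, as a percentage of the substrate charged, in south
* final target, as a percentage of the substrate charged, in west
* final target, as a percentage of the substrate charged, in north-east

Let y be target as a fraction of the substrate charged and b the partner charged per substrate. We take the partner's decay as first order and its capture as proportional to the unspent substrate, which gives b = y + κ·ln(1/(1 − y)). The isomer of the product is neglected. Here κ, our waste number (the inverse of a selectivity factor), is the partner lost per unit of that logarithm; in maple the κ term is the larger one, and y beside it the correction. The last readings, each with its scatter, give κ = 1.77 in maple, 3.04 in elm and 5.79 in birch. Birch, at half the substrate of elm and the same temperature but with twice the equivalents, carries nearly twice the κ; our rule has no place for the equivalents in κ, so we scale κ inversely with substrate. Scaling birch to 20 mM and taking its geometric mean with maple gives, for 25 °C, 2.26.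

With the last cedar reading as the correction, south comes to 39.1%, which we take as our floor for south-west. The ceiling is the whole substrate charge. Maple's first reading, at 20 °C, puts target formation up to 0.417 h at 0.662 h⁻¹ of the charge on average; the inverse of that rate is 1.51 h, shorter than the feed time, so we expect the fed partner to find tautomer waiting. If, as our guess, that brings κ to 1.13, half the batch estimate, our rule puts south-west at 57.2%, and we commit to south-west as highest.

The forecast chose north-east, with 45.5% there, 42% in north-west, 38% in west, 37% in south and 38.5% in south-west, just under our floor, on the ground that “All consumption steps are first order in partner, so feeding at 25 °C barely changes the split”.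

The flasks give 49.1% in north-west, 65.7% in south-west, 37.4% in south, 62.1% in west and 42.6% in north-east, so the highest is south-west.

    substrate ⇌ tautomer (K = 0.611, k = 6.18 × 10⁻⁴ s⁻¹, Ea = 88.0 kJ mol⁻¹, ΔH = −79.0 kJ mol⁻¹)
    substrate + coupling partner → isomer of the product (k = 0.00434 M⁻¹ s⁻¹, Ea = 64.0 kJ mol⁻¹)
    coupling partner + tautomer → target (k = 0.261 M⁻¹ s⁻¹, Ea = 42.0 kJ mol⁻¹)
    coupling partner → decomposed reagent (k = 0.00118 s⁻¹, Ea = 99.0 kJ mol⁻¹)
    (constants at 25 °C)

Read back from its result by our rule, south-west has κ = 0.787, below both our batch estimate 2.26 and our halved 1.13. The neighbouring flask repeats south-west with 34 mM of substrate, so κ scales to 0.463. The same rule then gives 78.1%, and that flask gave 75.9%.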